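I had no rate constants for this flask, and alpha, the one earlier run, never changed the coupling partner, so my reckoning had to start from the charges and the readings.

- alpha: left-handed substrate 0.60 M; right-handed substrate 0.60 M; coupling partner 1.8 M; free catalyst 0.70 mM; impurity 0.11 mM; run made earlier
- flask: left-handed substrate 1.2 M; coupling partner 1.80 M; free catalyst 0.70 mM; impurity 0.11 mM; right-handed substrate 1.2 M

- alpha (time / h: left-handed product / %): 2.00: 15.5; 5.00: 32.5; 10.0: 47.6; 15.0: 48.9

(scatter of a reading: 1 percentage point)

1. apparent order in coupling partner when 50% of the left-handed substrate and right-handed substrate together are converted (percent change of the rate of making left-handed product for one percent more coupling partner charged)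

Reading down the table, alpha's left-handed product climbed to 47.6% at 10.0 h and gained 1.3 percentage points more by 15.0 h, close to the scatter of 1 point. So alpha's left-handed product stood near half of the racemate charged, which is the left-handed substrate's own share of the charge, and alpha's table holds no reading of the right-handed substrate.

Each unit of product takes one unit of coupling partner, so in this flask 50% conversion of both substrates together leaves a fraction 33.3% of the partner charged. One percent more charged then means 3.00 percent more left, and I called this ratio the leverage, the charge of coupling partner over what is left of it at the moment looked at.

My first answer took the order in coupling partner as one, a guess that alpha cannot test, which made the apparent order equal to the leverage. Going round once more, I supposed that the partner speeds the reactions of both mirror substrates alike. The selectivity factor then stays put, the left-handed substrate remaining at that conversion stays the same, and the answer stayed at 3.00.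

The forecast was lower than my reckoning, at 2.6 within 1 to 3.2, on the guess of “a little less if the partner binds the catalyst”.

The flask gave an apparent order of 3.3, with these steps:

    coupling partner + catalyst intermediate A → free catalyst + left-handed product (k = 112 M⁻¹ h⁻¹)
    free catalyst + impurity → spent catalyst A (k = 5490 M⁻¹ h⁻¹)
    free catalyst + left-handed substrate ⇌ catalyst intermediate A (K = 8.64 M⁻¹, k = 12700 M⁻¹ h⁻¹)
    free catalyst + right-handed substrate ⇌ catalyst intermediate B (K = 0.180 M⁻¹, k = 461 M⁻¹ h⁻¹)
    free catalyst → spent catalyst B (k = 0.0166 h⁻¹)
    coupling partner + catalyst intermediate B → free catalyst + right-handed product (k = 53.2 M⁻¹ h⁻¹)

At that conversion, reached after 25.7 h, the rate of making left-handed product changed by 0.63 percent for one percent more on the rate constant of coupling partner with catalyst intermediate B. The order stood at 1.10 times the leverage of this flask. Alpha's charge gives a leverage of 1.50 at 50% conversion, half of this flask's 3.00.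

The readings were generated by integration from invented constants, and the scatter is random.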